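**Retrosynthetic overview**

1. The acid is released last from its tert-butyl ester; the butenolide is attached just before by Negishi coupling of a C12 bromide with 3-bromofuran-2(5H)-one.
2. Key step: ring B is closed onto ring A by forming the C9–C10 bond in an iron-hydride (MHAT) radical 6-endo cyclisation of a 1,1-disubstituted alkene onto a (Z)-2-(1-acyloxyalkyl)enoate. Loss of the C7 acyloxy group installs the 7,8-alkene, and C9 and C10 are set from C5/C6.
3. The cyclisation precursor comes from a reductive (hydroalumination) aldol of a five-carbon bromo-ynoate with an α-tigloyloxy aldehyde.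
4. C5 and C6 are set together by a catalytic enantioselective syn Mukaiyama aldol between the enolsilane of 3,3-dimethylcyclohexanone and dimethoxyacetaldehyde.
5. Ring order: ring A is bought (3-methylcyclohexenone), ring B is made in the radical step, and the butenolide ring is bought.

Assumption: 3-bromofuran-2(5H)-one, tigloyl chloride, 4-bromobut-1-yne and 2,2-dimethoxyacetaldehyde (dried from its commercial aqueous solution) are taken as commercial. Locants C1–C20 in the explanations follow labdane numbering (C17 = carboxyl carbon, C20 = angular methyl).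

**Route**

Step 1
Reactants: 1 3-methylcyclohex-2-en-1-one
Product: 3 [(3,3-dimethylcyclohex-1-en-1-yl)oxy](trimethyl)silane, via bromomagnesium enolate 2 (not isolated)
Conditions: MeMgBr, CuBr·SMe2 (5 mol %), TMSCl, THF, −40 to 0 °C; Et3N, NaHCO3 work-up
Reagents that add atoms: methylmagnesium bromide C[Mg]Br; chlorotrimethylsilane C[Si](C)(C)Cl
Why: Copper-catalysed conjugate addition of the methyl Grignard reagent creates the gem-dimethyl carbon (C4) and the regiodefined enolate is trapped as its silyl enol ether; no stereocentre is formed.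

Step 2
Reactants: 3 [(3,3-dimethylcyclohex-1-en-1-yl)oxy](trimethyl)silane; 4 2,2-dimethoxyacetaldehyde
Product: 6 (2R)-2-[(1R)-1-hydroxy-2,2-dimethoxyethyl]-3,3-dimethylcyclohexan-1-one, via trimethylsilyl ether 5 (not isolated)
Conditions: [Cu((R,R)-Ph-pybox)](SbF6)2 (10 mol %), CH2Cl2, −78 to −40 °C; then 1 M HCl, THF, 0 °C
Reagents that add atoms: none
Why: Chelation-controlled enantioselective Mukaiyama aldol: the α-alkoxy aldehyde binds divalent copper in a bidentate way, the (R,R)-ligand is chosen to leave its re face open (mirror image of the si-face delivery of the (S,S)-complex), and the open transition state gives the syn adduct whatever the enolsilane geometry, so C5 and C6 are set together.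

Step 3
Reactants: 6 (2R)-2-[(1R)-1-hydroxy-2,2-dimethoxyethyl]-3,3-dimethylcyclohexan-1-one; 7 (2E)-2-methylbut-2-enoyl chloride (tigloyl chloride)
Product: 8 (1R)-1-[(1R)-2,2-dimethyl-6-oxocyclohexyl]-2,2-dimethoxyethyl (2E)-2-methylbut-2-enoate
Conditions: 7, pyridine, DMAP (cat.), CH2Cl2, 0 °C to rt
Reagents that add atoms: none
Why: DMAP-catalysed acylation puts the natural tiglate on O6 early, where it also serves as the protecting group; no stereocentre is touched.

Step 4
Reactants: 8 (1R)-1-[(1R)-2,2-dimethyl-6-oxocyclohexyl]-2,2-dimethoxyethyl (2E)-2-methylbut-2-enoate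
Product: 9 (1R)-1-[(1S)-2,2-dimethyl-6-methylidenecyclohexyl]-2,2-dimethoxyethyl (2E)-2-methylbut-2-enoate
Conditions: Zn, CH2Br2, TiCl4, THF (reagent aged at 5 °C); then 8, CH2Cl2, 0 °C to rt
Reagents that add atoms: dibromomethane BrCBr
Why: Takai–Lombardo methylenation is non-basic, so the β-acyloxy ketone neither eliminates nor epimerises at C5, esters and the acetal are left alone, and the 1,1-disubstituted alkene needed for the radical step is installed (the descriptor at C5 changes from R to S only through priorities).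

Step 5
Reactants: 9 (1R)-1-[(1S)-2,2-dimethyl-6-methylidenecyclohexyl]-2,2-dimethoxyethyl (2E)-2-methylbut-2-enoate
Product: 11 (1R)-1-[(1S)-2,2-dimethyl-6-methylidenecyclohexyl]-2-oxoethyl (2E)-2-methylbut-2-enoate, via collidinium salt 10 (not isolated)
Conditions: TESOTf, 2,4,6-collidine, CH2Cl2, 0 °C; then H2O
Reagents that add atoms: water O
Why: Silyl triflate–collidine acetal cleavage goes through a pyridinium N,O-acetal that water hydrolyses without protic acid, so the exocyclic alkene does not migrate and the ester survives; the α-acyloxy aldehyde is used at once to avoid C6 epimerisation.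

Step 6
Reactants: 12 4-bromobut-1-yne
Product: 14 tert-butyl 5-bromopent-2-ynoate, via lithium acetylide 13 (not isolated)
Conditions: n-BuLi, THF, −78 °C; Boc2O, −78 to −20 °C; aq. NH4Cl
Reagents that add atoms: di-tert-butyl dicarbonate CC(C)(C)OC(=O)OC(=O)OC(C)(C)C
Why: Deprotonation of the terminal alkyne is far faster than attack on the primary bromide at −78 °C, and acylation of the acetylide with Boc2O gives the tert-butyl ynoate (C17, C8, C9, C11, C12).

Step 7
Reactants: 11 (1R)-1-[(1S)-2,2-dimethyl-6-methylidenecyclohexyl]-2-oxoethyl (2E)-2-methylbut-2-enoate; 14 tert-butyl 5-bromopent-2-ynoate; 7 (2E)-2-methylbut-2-enoyl chloride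
Product: 17 tert-butyl (2Z)-5-bromo-2-[(2R)-2-[(1S)-2,2-dimethyl-6-methylidenecyclohexyl]-1,2-bis{[(2E)-2-methylbut-2-enoyl]oxy}ethyl]pent-2-enoate, via vinylalane 15 (not isolated), via aluminium alkoxide 16 (not isolated)
Conditions: 14 (1.5 equiv), DIBAL-H (1.4 equiv), HMPA, THF, 0 °C; then 11, −78 to −20 °C; then 7, pyridine, DMAP, −20 °C to rt
Reagents that add atoms: none
Why: Reductive aldol by conjugate syn-hydroalumination: H and Al add cis so C11 ends cis to the ester, the α-aluminated enoate adds to the aldehyde with retention to give the (Z)-configured Morita–Baylis–Hillman-type alkoxide, and acylation in the same flask with the same acyl chloride makes any 1,2-acyl shift between O6 and O7 degenerate; C7 forms as an epimer mixture that is erased in step 8.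

Step 8
Reactants: 17 tert-butyl (2Z)-5-bromo-2-[(2R)-2-[(1S)-2,2-dimethyl-6-methylidenecyclohexyl]-1,2-bis{[(2E)-2-methylbut-2-enoyl]oxy}ethyl]pent-2-enoate
Product: 19 tert-butyl (1R,4S,4aS,8aR)-1-(2-bromoethyl)-5,5,8a-trimethyl-4-{[(2E)-2-methylbut-2-enoyl]oxy}-1,4,4a,5,6,7,8,8a-octahydronaphthalene-2-carboxylate, via ester enolate 18 (not isolated)
Conditions: Fe(acac)3 (0.5 equiv), PhSi(OiPr)H2 (2.5 equiv), THF (0.02 M), 40 °C
Reagents that add atoms: none
Why: Proposed new method: the trivalent iron hydride formed from Fe(acac)3 and the silane transfers a hydrogen atom to the CH2 terminus of the 1,1-disubstituted alkene (Markovnikov MHAT), the tertiary C10 radical adds 6-endo to C9, the β-carbon of the tethered enoate (polarity-matched, and the same ring closure as the second cyclisation of a radical polyene cascade, so a chair transition state with the C5 tether, the C6 ester and the C11 chain equatorial gives the trans-decalin with 10β-methyl and 9α-H, the (Z)-alkene being what places C11 equatorial), the α-ester radical is reduced by divalent iron to the enolate, and this expels the C7 tiglate (E1cB) to give the 7,8-alkene; the closest known reactions are iron-hydride reductive olefin coupling (intramolecular Giese reaction) and radical addition–β-elimination on Morita–Baylis–Hillman esters.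

Step 9
Reactants: 19 tert-butyl (1R,4S,4aS,8aR)-1-(2-bromoethyl)-5,5,8a-trimethyl-4-{[(2E)-2-methylbut-2-enoyl]oxy}-1,4,4a,5,6,7,8,8a-octahydronaphthalene-2-carboxylate; 20 3-bromofuran-2(5H)-one
Product: 22 tert-butyl (1R,4S,4aS,8aR)-5,5,8a-trimethyl-4-{[(2E)-2-methylbut-2-enoyl]oxy}-1-[2-(2-oxo-2,5-dihydrofuran-3-yl)ethyl]-1,4,4a,5,6,7,8,8a-octahydronaphthalene-2-carboxylate, via alkylzinc bromide 21 (not isolated)
Conditions: Zn dust, LiCl, THF, 40 °C; then 20, Pd(OAc)2 (5 mol %), SPhos (10 mol %), rt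
Reagents that add atoms: none
Why: Zinc insertion into the primary C–Br bond followed by Negishi coupling (fast oxidative addition of zerovalent palladium to the activated α-bromobutenolide) forms C12–C13 under neutral conditions that spare the tiglate, the butenolide and the hindered allylic ester; no stereocentre is involved.

Step 10
Reactants: 22 tert-butyl (1R,4S,4aS,8aR)-5,5,8a-trimethyl-4-{[(2E)-2-methylbut-2-enoyl]oxy}-1-[2-(2-oxo-2,5-dihydrofuran-3-yl)ethyl]-1,4,4a,5,6,7,8,8a-octahydronaphthalene-2-carboxylate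
Product: 23 (1R,4S,4aS,8aR)-5,5,8a-trimethyl-4-{[(2E)-2-methylbut-2-enoyl]oxy}-1-[2-(2-oxo-2,5-dihydrofuran-3-yl)ethyl]-1,4,4a,5,6,7,8,8a-octahydronaphthalene-2-carboxylic acid (CNP0245290.2)
Conditions: TFA, CH2Cl2, 0 °C to rt
Reagents that add atoms: none
Why: Acidolysis of the tert-butyl ester (loss of isobutene) frees the acid without touching the tiglate, the butenolide or the C6–O bond, whose ionisation is disfavoured by the electron-poor alkene.

**Compound list**

1 | 3-methylcyclohex-2-en-1-one | CC1=CC(=O)CCC1 | starting material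
2 | bromomagnesium 3,3-dimethylcyclohex-1-en-1-olate | CC1(C)CCCC(O[Mg]Br)=C1 | intermediate (not isolated)
3 | [(3,3-dimethylcyclohex-1-en-1-yl)oxy](trimethyl)silane | C[Si](C)(C)OC1=CC(C)(C)CCC1 | intermediate
4 | 2,2-dimethoxyacetaldehyde | COC(OC)C=O | starting material
5 | (2R)-2-[(1R)-2,2-dimethoxy-1-(trimethylsilyloxy)ethyl]-3,3-dimethylcyclohexan-1-one | C[Si](C)(C)O[C@@H](C(OC)OC)[C@@H]1C(=O)CCCC1(C)C | intermediate (not isolated)
6 | (2R)-2-[(1R)-1-hydroxy-2,2-dimethoxyethyl]-3,3-dimethylcyclohexan-1-one (syn aldol) | O[C@@H](C(OC)OC)[C@@H]1C(=O)CCCC1(C)C | intermediate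
7 | (2E)-2-methylbut-2-enoyl chloride (tigloyl chloride) | C/C=C(\C)C(Cl)=O | starting material
8 | (1R)-1-[(1R)-2,2-dimethyl-6-oxocyclohexyl]-2,2-dimethoxyethyl (2E)-2-methylbut-2-enoate | C/C=C(\C)C(=O)O[C@@H](C(OC)OC)[C@@H]1C(=O)CCCC1(C)C | intermediate
9 | (1R)-1-[(1S)-2,2-dimethyl-6-methylidenecyclohexyl]-2,2-dimethoxyethyl (2E)-2-methylbut-2-enoate | C/C=C(\C)C(=O)O[C@@H](C(OC)OC)[C@@H]1C(=C)CCCC1(C)C | intermediate
10 | 1-[(2R)-2-[(1S)-2,2-dimethyl-6-methylidenecyclohexyl]-1-methoxy-2-{[(2E)-2-methylbut-2-enoyl]oxy}ethyl]-2,4,6-trimethylpyridin-1-ium trifluoromethanesulfonate (C1 of the ethyl chain as a mixture) | C/C=C(\C)C(=O)O[C@@H](C(OC)[n+]1c(C)cc(C)cc1C)[C@@H]1C(=C)CCCC1(C)C.[O-]S(=O)(=O)C(F)(F)F | intermediate (not isolated)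
11 | (1R)-1-[(1S)-2,2-dimethyl-6-methylidenecyclohexyl]-2-oxoethyl (2E)-2-methylbut-2-enoate | C/C=C(\C)C(=O)O[C@@H](C=O)[C@@H]1C(=C)CCCC1(C)C | intermediate
12 | 4-bromobut-1-yne | C#CCCBr | starting material
13 | (4-bromobut-1-yn-1-yl)lithium | [Li]C#CCCBr | intermediate (not isolated)
14 | tert-butyl 5-bromopent-2-ynoate | CC(C)(C)OC(=O)C#CCCBr | intermediate
15 | tert-butyl (2E)-2-[bis(2-methylpropyl)alumanyl]-5-bromopent-2-enoate (C11 cis to the ester) | BrCC/C=C(\C(=O)OC(C)(C)C)[Al](CC(C)C)CC(C)C | intermediate (not isolated)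
16 | tert-butyl (2Z)-2-[(2R)-1-{[bis(2-methylpropyl)alumanyl]oxy}-2-[(1S)-2,2-dimethyl-6-methylidenecyclohexyl]-2-{[(2E)-2-methylbut-2-enoyl]oxy}ethyl]-5-bromopent-2-enoate (C7 epimers) | BrCC/C=C(\C(=O)OC(C)(C)C)C(O[Al](CC(C)C)CC(C)C)[C@H](OC(=O)/C(C)=C/C)[C@@H]1C(=C)CCCC1(C)C | intermediate (not isolated)
17 | tert-butyl (2Z)-5-bromo-2-[(2R)-2-[(1S)-2,2-dimethyl-6-methylidenecyclohexyl]-1,2-bis{[(2E)-2-methylbut-2-enoyl]oxy}ethyl]pent-2-enoate (C7 epimers) | BrCC/C=C(\C(=O)OC(C)(C)C)C(OC(=O)/C(C)=C/C)[C@H](OC(=O)/C(C)=C/C)[C@@H]1C(=C)CCCC1(C)C | intermediate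
18 | iron-bound tert-butyl ester enolate of the cyclised trans-decalin (C9–C10 bond formed, C7 still bearing tigloyloxy; ring stereocentres as in 19; drawn as the anion) | C/C=C(\C)C(=O)O[C@H]1C(OC(=O)/C(C)=C/C)C(=C([O-])OC(C)(C)C)[C@H](CCBr)[C@@]2(C)CCCC(C)(C)[C@H]12 | intermediate (not isolated)
19 | tert-butyl (1R,4S,4aS,8aR)-1-(2-bromoethyl)-5,5,8a-trimethyl-4-{[(2E)-2-methylbut-2-enoyl]oxy}-1,4,4a,5,6,7,8,8a-octahydronaphthalene-2-carboxylate | C/C=C(\C)C(=O)O[C@H]1C=C(C(=O)OC(C)(C)C)[C@H](CCBr)[C@@]2(C)CCCC(C)(C)[C@H]12 | intermediate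
20 | 3-bromofuran-2(5H)-one | O=C1OCC=C1Br | starting material
21 | bromo{2-[(1R,4S,4aS,8aR)-2-(tert-butoxycarbonyl)-5,5,8a-trimethyl-4-{[(2E)-2-methylbut-2-enoyl]oxy}-1,4,4a,5,6,7,8,8a-octahydronaphthalen-1-yl]ethyl}zinc | C/C=C(\C)C(=O)O[C@H]1C=C(C(=O)OC(C)(C)C)[C@H](CC[Zn]Br)[C@@]2(C)CCCC(C)(C)[C@H]12 | intermediate (not isolated)
22 | tert-butyl (1R,4S,4aS,8aR)-5,5,8a-trimethyl-4-{[(2E)-2-methylbut-2-enoyl]oxy}-1-[2-(2-oxo-2,5-dihydrofuran-3-yl)ethyl]-1,4,4a,5,6,7,8,8a-octahydronaphthalene-2-carboxylate | C/C=C(\C)C(=O)O[C@H]1C=C(C(=O)OC(C)(C)C)[C@H](CCC2=CCOC2=O)[C@@]2(C)CCCC(C)(C)[C@H]12 | intermediate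
23 | (1R,4S,4aS,8aR)-5,5,8a-trimethyl-4-{[(2E)-2-methylbut-2-enoyl]oxy}-1-[2-(2-oxo-2,5-dihydrofuran-3-yl)ethyl]-1,4,4a,5,6,7,8,8a-octahydronaphthalene-2-carboxylic acid | C/C=C(\C)C(=O)O[C@H]1C=C(C(=O)O)[C@H](CCC2=CCOC2=O)[C@@]2(C)CCCC(C)(C)[C@H]12 | target

**Step count and risks**

Total step count: 10. Longest linear sequence: 9 steps (steps 1–5, then 7–10); step 6 is a one-step side branch.

The three steps most likely to fail:

Step 8 (radical ring closure with elimination). The cyclised α-ester radical may be reduced and protonated instead of expelling tiglate, or the chain may be quenched before elimination. The fallback sets out from 17 and comes back at 19. Compound 17 is cyclised under the classical protic reductive olefin coupling conditions (Fe(acac)3, PhSiH3, EtOH/ethylene glycol, 60 °C), which end with hydrogen at C8 and give the saturated tert-butyl 1-(2-bromoethyl)-5,5,8a-trimethyl-3,4-bis(tigloyloxy)decahydronaphthalene-2-carboxylate F1. This is isolated, and the 7,8-alkene is then introduced in a separate E1cB step (LiHMDS, THF, −78 to 0 °C), which gives 19.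

Step 7 (hydroalumination aldol). The (Z)-selectivity or the addition to the hindered α-acyloxy aldehyde may be poor. The fallback sets out from 14 and 11 and comes back at 17. Syn-hydrostannylation of 14 (Bu3SnH, Pd(PPh3)4, THF) gives tert-butyl (2E)-5-bromo-2-(tributylstannyl)pent-2-enoate F2. Iododestannylation (I2, CH2Cl2, 0 °C) gives tert-butyl (2E)-5-bromo-2-iodopent-2-enoate F3 with retention. Nozaki–Hiyama–Kishi coupling of F3 with 11 (CrCl2, NiCl2 cat., DMF) gives the allylic alcohol tert-butyl (2Z)-5-bromo-2-[(2R)-2-[(1S)-2,2-dimethyl-6-methylidenecyclohexyl]-1-hydroxy-2-{[(2E)-2-methylbut-2-enoyl]oxy}ethyl]pent-2-enoate F4. Acylation with 7 (pyridine, DMAP) then gives 17; an acyl shift at the alcohol stage is again harmless.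

Step 2 (copper-catalysed aldol). The nucleophilic carbon sits next to a quaternary centre, and dimethoxyacetaldehyde is a less proven chelating partner, so rate, syn selectivity or ee may fall short. The fallback sets out from 1 and 4 and comes back at 9. Conjugate methylation of 1 with Me2CuLi and trapping with PhNTf2 gives 3,3-dimethylcyclohex-1-en-1-yl trifluoromethanesulfonate F5. Coupling with CH2(Bpin)2 (Pd(OAc)2, SPhos, KOH, dioxane/H2O) gives the allylboronate 2-[(3,3-dimethylcyclohex-1-en-1-yl)methyl]-4,4,5,5-tetramethyl-1,3,2-dioxaborolane F6. Chiral phosphoric acid (TRIP)-catalysed allylboration of 4 goes through the closed chair transition state and gives the anti alcohol (1S)-1-[(1S)-2,2-dimethyl-6-methylidenecyclohexyl]-2,2-dimethoxyethan-1-ol F7, with C5 correct, C6 epimeric and the exocyclic alkene already in place. Dess–Martin oxidation gives 1-[(1S)-2,2-dimethyl-6-methylidenecyclohexyl]-2,2-dimethoxyethan-1-one F8. Felkin–Anh reduction (NaBH4, CeCl3·7H2O, MeOH, −78 °C; hydride anti to the quaternary C4) gives the syn alcohol (1R)-1-[(1S)-2,2-dimethyl-6-methylidenecyclohexyl]-2,2-dimethoxyethan-1-ol F9. Acylation with 7 (pyridine, DMAP) gives 9.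

**Further compounds**

F1 | step 8 | tert-butyl 1-(2-bromoethyl)-5,5,8a-trimethyl-3,4-bis{[(2E)-2-methylbut-2-enoyl]oxy}decahydronaphthalene-2-carboxylate (C1, C4, C4a, C8a as in 19; C2 and C3 as mixtures) | C/C=C(\C)C(=O)O[C@H]1C(OC(=O)/C(C)=C/C)C(C(=O)OC(C)(C)C)[C@H](CCBr)[C@@]2(C)CCCC(C)(C)[C@H]12
F2 | step 7 | tert-butyl (2E)-5-bromo-2-(tributylstannyl)pent-2-enoate | BrCC/C=C(\C(=O)OC(C)(C)C)[Sn](CCCC)(CCCC)CCCC
F3 | step 7 | tert-butyl (2E)-5-bromo-2-iodopent-2-enoate | BrCC/C=C(\C(=O)OC(C)(C)C)I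
F4 | step 7 | tert-butyl (2Z)-5-bromo-2-[(2R)-2-[(1S)-2,2-dimethyl-6-methylidenecyclohexyl]-1-hydroxy-2-{[(2E)-2-methylbut-2-enoyl]oxy}ethyl]pent-2-enoate (C7 epimers) | BrCC/C=C(\C(=O)OC(C)(C)C)C(O)[C@H](OC(=O)/C(C)=C/C)[C@@H]1C(=C)CCCC1(C)C
F5 | step 2 | 3,3-dimethylcyclohex-1-en-1-yl trifluoromethanesulfonate | CC1(C)CCCC(OS(=O)(=O)C(F)(F)F)=C1
F6 | step 2 | 2-[(3,3-dimethylcyclohex-1-en-1-yl)methyl]-4,4,5,5-tetramethyl-1,3,2-dioxaborolane | CC1(C)CCCC(CB2OC(C)(C)C(C)(C)O2)=C1
F7 | step 2 | (1S)-1-[(1S)-2,2-dimethyl-6-methylidenecyclohexyl]-2,2-dimethoxyethan-1-ol | O[C@H](C(OC)OC)[C@@H]1C(=C)CCCC1(C)C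
F8 | step 2 | 1-[(1S)-2,2-dimethyl-6-methylidenecyclohexyl]-2,2-dimethoxyethan-1-one | O=C(C(OC)OC)[C@@H]1C(=C)CCCC1(C)C
F9 | step 2 | (1R)-1-[(1S)-2,2-dimethyl-6-methylidenecyclohexyl]-2,2-dimethoxyethan-1-ol | O[C@@H](C(OC)OC)[C@@H]1C(=C)CCCC1(C)C
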